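**Retrosynthetic overview**

1. Target 24 ⇐ 23 ⇐ 22 (formylation, desilylation); 22 ⇐ 21 ⇐ 20 by syn-dehydration of a 10β-hydroxyl and hydroxyl-directed hydrogenation of a C8 exocyclic methylene (diterpenoid numbering; C19 is the ester carbon on C4).
2. Key disconnection: ring B of ketol 20 is cut at C6–C7 and at C9–C10, a convergent [3+3] union of the ring-A β-iodo ketone 7 (as zinc homoenolate: C6 nucleophile, C10 carbonyl electrophile) with the 2-(silylmethyl)allyl bromide 17 (C7 electrophile, C9 allylsilane nucleophile). The two fragments have ten and eleven skeletal carbons and meet at the quaternary C9.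
3. Enabling feature: in ring A, C6 and C10 are 1,3-related through C5 (β-carbon and carbonyl carbon of one ketone), which matches the 1,3-related C7 and C9 across C8, whose extra carbon becomes C17. C6 and the C19 ester are cis on C5/C4, so a temporary γ-lactone fixes C5, and the axial ester then steers the attack on C10.
4. 7 ⇐ cis-fused keto-lactone 4 ⇐ silyl enol ether 2 ⇐ enone ester 1 (asymmetric conjugate methylation sets C4). 17 ⇐ alkynol 14 (anti-carbomagnesiation/methylation fixes the alkene geometry that becomes C9) ⇐ aldehyde 11 ⇐ geraniol 8.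
5. Order of rings: ring A is present in 1; the temporary lactone ring is made in step 2 and opened in step 3; ring B is formed in step 11.

Key step: step 11

Remark: positions are named by the halimane diterpenoid numbering of the target (C19 ester and C18 methyl on C4; ring fusion C5/C10; C17 on C8; C20 and the C11–C16 side chain on C9). α/β refer to the usual drawing with ring A on the left, in which the C19 ester is β.

**Route**

Step 1
Reactants: 1 methyl 3-oxocyclohex-1-ene-1-carboxylate
Product: 2 methyl (1S)-1-methyl-3-[(trimethylsilyl)oxy]cyclohex-2-ene-1-carboxylate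
Conditions: Me2Zn (1.5 equiv), (CuOTf)2·C6H6 (2.5 mol %), chiral sulfonate-bridged imidazolinium salt as N-heterocyclic carbene precursor (5 mol %, the antipode that leads to the (S) product), t-BuOMe, −30 °C; then TMSOTf, −30 → 0 °C
Reagents that add atoms: dimethylzinc (C[Zn]C); trimethylsilyl trifluoromethanesulfonate (C[Si](C)(C)OS(=O)(=O)C(F)(F)F)
Why: Copper-catalysed asymmetric conjugate addition of a dialkylzinc to a β-alkoxycarbonyl cyclic enone should create the quaternary C4 centre (S) by enantioface control of the chiral copper–carbene complex, and O-silylation of the zinc enolate fixes the enol double bond toward C5.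

Step 2
Reactants: 2 methyl (1S)-1-methyl-3-[(trimethylsilyl)oxy]cyclohex-2-ene-1-carboxylate
Product: 4 (3aR,7aS)-7a-methyl-3a,6,7,7a-tetrahydroisobenzofuran-1,4(3H,5H)-dione, via hydroxymethyl ketone 3 (not isolated)
Conditions: aq. HCHO (37 %), Sc(OTf)3 (5 mol %), THF–H2O, 25 °C; then TsOH·H2O (10 mol %), PhMe, 60 °C
Reagents that add atoms: formaldehyde (C=O)
Why: A Mukaiyama aldol reaction with aqueous formaldehyde places C6 on the only enol carbon, and since only the C5 epimer with the hydroxymethyl group cis to the ester can close the γ-lactone while the other epimer equilibrates through the enol under the acid, the cis ring fusion (3aR,7aS) should be set under thermodynamic control.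

Step 3
Reactants: 4 (3aR,7aS)-7a-methyl-3a,6,7,7a-tetrahydroisobenzofuran-1,4(3H,5H)-dione
Product: 7 methyl (1S,2S)-2-(iodomethyl)-1-methyl-3-oxocyclohexane-1-carboxylate, via silyl ester 5 (not isolated), via iodo acid 6 (not isolated)
Conditions: TMSI (1.5 equiv), CH2Cl2, 0 → 25 °C, dark; then MeOH, 0 °C; then TMSCHN2, PhMe–MeOH, 0 °C
Reagents that add atoms: iodotrimethylsilane (C[Si](C)(C)I); (trimethylsilyl)diazomethane (C[Si](C)(C)C=[N+]=[N-])
Why: Iodide opens the silyl-activated γ-lactone by SN2 attack at the primary C6–O carbon and the acid is methylated with the diazoalkane, all without base, so the β-iodo ketone should neither eliminate nor epimerise and C5 keeps the configuration fixed by the lactone.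

Step 4
Reactants: 8 geraniol, (2E)-3,7-dimethylocta-2,6-dien-1-ol
Product: 9 tert-butyl{[(2E)-3,7-dimethylocta-2,6-dien-1-yl]oxy}dimethylsilane
Conditions: TBSCl, imidazole, DMF, 25 °C
Reagents that add atoms: tert-butyldimethylsilyl chloride (CC(C)(C)[Si](C)(C)Cl)
Why: Standard silylation protects the C15 oxygen through the organometallic steps; no stereocentre is formed.

Step 5
Reactants: 9 tert-butyl{[(2E)-3,7-dimethylocta-2,6-dien-1-yl]oxy}dimethylsilane
Product: 10 tert-butyl{[(2E)-5-(3,3-dimethyloxiran-2-yl)-3-methylpent-2-en-1-yl]oxy}dimethylsilane (racemic at the oxirane carbon)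
Conditions: mCPBA (1.0 equiv), CH2Cl2, −20 °C
Reagents that add atoms: 3-chloroperoxybenzoic acid (OOC(=O)c1cccc(Cl)c1)
Why: Prilezhaev epoxidation should take place at the more electron-rich terminal alkene, the 2,3-alkene being deactivated by the allylic oxygen; the new centre is racemic and is destroyed in step 6.

Step 6
Reactants: 10 tert-butyl{[(2E)-5-(3,3-dimethyloxiran-2-yl)-3-methylpent-2-en-1-yl]oxy}dimethylsilane
Product: 11 (4E)-6-{[tert-butyl(dimethyl)silyl]oxy}-4-methylhex-4-enal
Conditions: H5IO6, THF–H2O, 0 °C
Reagents that add atoms: none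
Why: Periodic acid opens the epoxide hydrolytically and cleaves the glycol (Malaprade cleavage) to the aldehyde whose carbonyl carbon becomes C9; no stereocentre remains.

Step 7
Reactants: 11 (4E)-6-{[tert-butyl(dimethyl)silyl]oxy}-4-methylhex-4-enal
Product: 12 tert-butyl{[(2E)-7,7-dibromo-3-methylhepta-2,6-dien-1-yl]oxy}dimethylsilane
Conditions: CBr4, PPh3, CH2Cl2, 0 °C
Reagents that add atoms: tetrabromomethane (BrC(Br)(Br)Br)
Why: First stage of the Corey–Fuchs sequence (Wittig-type dibromomethylenation of the aldehyde); no stereocentre is formed.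

Step 8
Reactants: 12 tert-butyl{[(2E)-7,7-dibromo-3-methylhepta-2,6-dien-1-yl]oxy}dimethylsilane
Product: 14 (6E)-8-{[tert-butyl(dimethyl)silyl]oxy}-6-methyloct-6-en-2-yn-1-ol, via lithium acetylide 13 (not isolated)
Conditions: n-BuLi (2.2 equiv), THF, −78 → 0 °C; then (CH2O)n, 0 → 25 °C; H2O
Reagents that add atoms: formaldehyde, as paraformaldehyde (C=O)
Why: Second stage of the Corey–Fuchs sequence, in which lithium–bromine exchange, α-elimination with 1,2-shift and addition of the acetylide to formaldehyde introduce C8 and C7; no stereocentre is formed.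

Step 9
Reactants: 14 (6E)-8-{[tert-butyl(dimethyl)silyl]oxy}-6-methyloct-6-en-2-yn-1-ol
Product: 16 (2Z,6E)-8-{[tert-butyl(dimethyl)silyl]oxy}-3,6-dimethyl-2-[(trimethylsilyl)methyl]octa-2,6-dien-1-ol, via alkenylmagnesium alkoxide 15 (not isolated)
Conditions: Me3SiCH2MgCl (3 equiv), CuI (10 mol %), THF, reflux; then MeI, 0 → 25 °C; H2O
Reagents that add atoms: (trimethylsilyl)methylmagnesium chloride (C[Si](C)(C)C[Mg]Cl); iodomethane (CI)
Why: Copper-catalysed anti-carbomagnesiation of the propargylic alkoxide puts the silylmethyl group on the alkyne carbon next to CH2O while magnesium is held cis to CH2O in a five-membered chelate, so C-methylation with retention should give the single tetrasubstituted alkene isomer with CH2OH cis to the new methyl group.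

Step 10
Reactants: 16 (2Z,6E)-8-{[tert-butyl(dimethyl)silyl]oxy}-3,6-dimethyl-2-[(trimethylsilyl)methyl]octa-2,6-dien-1-ol
Product: 17 tert-butyl{[(2E,6E)-8-bromo-3,6-dimethyl-7-[(trimethylsilyl)methyl]octa-2,6-dien-1-yl]oxy}dimethylsilane
Conditions: CBr4, PPh3, CH2Cl2, −20 °C
Reagents that add atoms: tetrabromomethane (BrC(Br)(Br)Br)
Why: Appel bromination by SN2 displacement at the primary allylic carbon should leave the alkene geometry and the allylsilane untouched; no stereocentre is formed.

Step 11
Reactants: 7 methyl (1S,2S)-2-(iodomethyl)-1-methyl-3-oxocyclohexane-1-carboxylate; 17 tert-butyl{[(2E,6E)-8-bromo-3,6-dimethyl-7-[(trimethylsilyl)methyl]octa-2,6-dien-1-yl]oxy}dimethylsilane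
Product: 20 methyl (4S,5S,9S,10R)-15-{[tert-butyl(dimethyl)silyl]oxy}-10-hydroxyhalima-8(17),13(E)-dien-19-oate (trans-fused; 10-OH β, 5-H α, 9-CH3 α), via zinc homoenolate 18 (not isolated), via allylated ketone 19 (not isolated)
Conditions: Zn (activated), LiCl, THF, 25 °C, cannula filtration from excess zinc; then 17, Pd2(dba)3 (2.5 mol %), P(2-furyl)3 (10 mol %), 0 → 25 °C; then solvent change to CH2Cl2, BF3·OEt2 (3 equiv), −78 °C; aq. NaHCO3 (telescoped, no isolation)
Reagents that add atoms: none
Why: Proposed new method: zinc inserts into the C6–I bond of 7 to give the β-zincio ketone 18 (a homoenolate, C6 nucleophilic, C10 carbonyl free), which transmetalates to the π-allylpalladium complex formed from 17 and is joined to its unsubstituted CH2 terminus, forming C6–C7 with the tetrasubstituted alkene geometry intact; BF3·OEt2 then activates the C10 ketone of 19, and the tethered allylsilane attacks it through its γ carbon C9 and loses the silyl group, forming C9–C10, the quaternary C9 and the C8 exocyclic methylene. The closest known reaction types are the palladium-catalysed Negishi allylation of functionalised alkylzinc halides (zinc homoenolates included) and the intramolecular Hosomi–Sakurai addition of 2-substituted allylsilanes to ketones; their one-flask union as a [3+3] annulation of a ketone homoenolate with a 2-(silylmethyl)allyl bromide is the untested part. Ring B is closed in a six-membered, chair-like transition state that is exo with respect to the carbonyl and endo with respect to the allylsilane double bond. C10 should be attacked on its equatorial (α) face because the axial C19 ester on C4, held cis to C6 by the earlier lactone, blocks the axial trajectory, which gives the trans-fused 10β-alkoxide; C9 is set by the alkene geometry of 17, since the methyl group cis to the tether carbon C7 must become axial (α) and the side chain equatorial, and C5 is carried unchanged from 7. The step needs coupling at the CH2 terminus and not at the fully substituted one, reductive elimination faster than β-hydride loss, and no enolisation at C5; the steric bias of the allyl unit, the furylphosphine ligand and the base-free, low-temperature Lewis-acid stage are relied on for these.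

Step 12
Reactants: 20 methyl (4S,5S,9S,10R)-15-{[tert-butyl(dimethyl)silyl]oxy}-10-hydroxyhalima-8(17),13(E)-dien-19-oate
Product: 21 methyl (4S,5S,8R,9S,10R)-15-{[tert-butyl(dimethyl)silyl]oxy}-10-hydroxyhalim-13(E)-en-19-oate (8-CH3 α)
Conditions: H2 (50 bar), [Rh(nbd)(dppb)]BF4 (5 mol %), CH2Cl2, 25 °C
Reagents that add atoms: none
Why: In this hydroxyl-directed homogeneous hydrogenation the axial C10 hydroxyl binds the cationic rhodium and delivers H2 to the β face of the C8 methylene, which is also the face not shielded by the axial C9 methyl, so C8 should form with the α (equatorial) methyl while the undirected trisubstituted side-chain alkene remains.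

Step 13
Reactants: 21 methyl (4S,5S,8R,9S,10R)-15-{[tert-butyl(dimethyl)silyl]oxy}-10-hydroxyhalim-13(E)-en-19-oate
Product: 22 methyl (4S,5R,8R,9S)-15-{[tert-butyl(dimethyl)silyl]oxy}halima-1(10),13(E)-dien-19-oate
Conditions: Burgess reagent (methyl N-(triethylammoniosulfonyl)carbamate), PhMe, 50 °C
Reagents that add atoms: none
Why: Syn elimination (Ei) of the tertiary sulfamate can only use a C1 hydrogen, because H5 is trans-diaxial to the C10 oxygen and C9 carries no hydrogen, so the 1(10)-alkene should form regioselectively and the C10 centre is removed.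

Step 14
Reactants: 22 methyl (4S,5R,8R,9S)-15-{[tert-butyl(dimethyl)silyl]oxy}halima-1(10),13(E)-dien-19-oate
Product: 23 methyl (4S,5R,8R,9S)-15-hydroxyhalima-1(10),13(E)-dien-19-oate
Conditions: TBAF, THF, 0 → 25 °C
Reagents that add atoms: none
Why: Fluoride-mediated desilylation of the primary allylic silyl ether should leave the ester and both alkenes untouched; no stereocentre is affected.

Step 15
Reactants: 23 methyl (4S,5R,8R,9S)-15-hydroxyhalima-1(10),13(E)-dien-19-oate
Product: 24 methyl (4S,5R,8R,9S)-15-(formyloxy)halima-1(10),13(E)-dien-19-oate (target, CNP0188193.1)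
Conditions: acetic formic anhydride, pyridine, CH2Cl2, 0 °C
Reagents that add atoms: acetic formic anhydride (CC(=O)OC=O)
Why: O-Formylation of the primary allylic alcohol with the mixed anhydride, which transfers the formyl group selectively, completes the target without touching any stereocentre.

**Compound list**

1 | methyl 3-oxocyclohex-1-ene-1-carboxylate | COC(=O)C1=CC(=O)CCC1 | starting material
2 | methyl (1S)-1-methyl-3-[(trimethylsilyl)oxy]cyclohex-2-ene-1-carboxylate | COC(=O)[C@@]1(C)CCCC(O[Si](C)(C)C)=C1 | intermediate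
3 | methyl (1S)-2-(hydroxymethyl)-1-methyl-3-oxocyclohexane-1-carboxylate (mixture of C2 epimers) | COC(=O)[C@@]1(C)CCCC(=O)C1CO | intermediate
4 | (3aR,7aS)-7a-methyl-3a,6,7,7a-tetrahydroisobenzofuran-1,4(3H,5H)-dione (cis-fused keto-lactone) | O=C3[C@@]1(C)CCCC(=O)[C@H]1CO3 | intermediate
5 | trimethylsilyl (1S,2S)-2-(iodomethyl)-1-methyl-3-oxocyclohexane-1-carboxylate | C[Si](C)(C)OC(=O)[C@@]1(C)CCCC(=O)[C@H]1CI | intermediate
6 | (1S,2S)-2-(iodomethyl)-1-methyl-3-oxocyclohexane-1-carboxylic acid | OC(=O)[C@@]1(C)CCCC(=O)[C@H]1CI | intermediate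
7 | methyl (1S,2S)-2-(iodomethyl)-1-methyl-3-oxocyclohexane-1-carboxylate | COC(=O)[C@@]1(C)CCCC(=O)[C@H]1CI | intermediate
8 | geraniol, (2E)-3,7-dimethylocta-2,6-dien-1-ol | CC(C)=CCC/C(C)=C/CO | starting material
9 | tert-butyl{[(2E)-3,7-dimethylocta-2,6-dien-1-yl]oxy}dimethylsilane | CC(C)=CCC/C(C)=C/CO[Si](C)(C)C(C)(C)C | intermediate
10 | tert-butyl{[(2E)-5-(3,3-dimethyloxiran-2-yl)-3-methylpent-2-en-1-yl]oxy}dimethylsilane (racemic at the oxirane carbon) | CC1(C)OC1CC/C(C)=C/CO[Si](C)(C)C(C)(C)C | intermediate
11 | (4E)-6-{[tert-butyl(dimethyl)silyl]oxy}-4-methylhex-4-enal | O=CCC/C(C)=C/CO[Si](C)(C)C(C)(C)C | intermediate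
12 | tert-butyl{[(2E)-7,7-dibromo-3-methylhepta-2,6-dien-1-yl]oxy}dimethylsilane | BrC(Br)=CCC/C(C)=C/CO[Si](C)(C)C(C)(C)C | intermediate
13 | [(5E)-7-{[tert-butyl(dimethyl)silyl]oxy}-5-methylhept-5-en-1-yn-1-yl]lithium | [Li]C#CCC/C(C)=C/CO[Si](C)(C)C(C)(C)C | intermediate
14 | (6E)-8-{[tert-butyl(dimethyl)silyl]oxy}-6-methyloct-6-en-2-yn-1-ol | OCC#CCC/C(C)=C/CO[Si](C)(C)C(C)(C)C | intermediate
15 | 3-[(3E)-5-{[tert-butyl(dimethyl)silyl]oxy}-3-methylpent-3-en-1-yl]-4-[(trimethylsilyl)methyl]-2,5-dihydro-1,2-oxamagnesole (cyclic alkenylmagnesium alkoxide) | C[Si](C)(C)CC1=C(CC/C(C)=C/CO[Si](C)(C)C(C)(C)C)[Mg]OC1 | intermediate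
16 | (2Z,6E)-8-{[tert-butyl(dimethyl)silyl]oxy}-3,6-dimethyl-2-[(trimethylsilyl)methyl]octa-2,6-dien-1-ol (CH2OH cis to the C3 methyl) | OC/C(C[Si](C)(C)C)=C(\C)CC/C(C)=C/CO[Si](C)(C)C(C)(C)C | intermediate
17 | tert-butyl{[(2E,6E)-8-bromo-3,6-dimethyl-7-[(trimethylsilyl)methyl]octa-2,6-dien-1-yl]oxy}dimethylsilane (CH2Br cis to the C6 methyl) | BrC/C(C[Si](C)(C)C)=C(\C)CC/C(C)=C/CO[Si](C)(C)C(C)(C)C | intermediate
18 | iodo{[(1S,2S)-2-(methoxycarbonyl)-2-methyl-6-oxocyclohexyl]methyl}zinc | COC(=O)[C@@]1(C)CCCC(=O)[C@H]1C[Zn]I | intermediate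
19 | methyl (1S,2S)-2-[(3Z,7E)-9-{[tert-butyl(dimethyl)silyl]oxy}-4,7-dimethyl-3-[(trimethylsilyl)methyl]nona-3,7-dien-1-yl]-1-methyl-3-oxocyclohexane-1-carboxylate | COC(=O)[C@@]1(C)CCCC(=O)[C@H]1CC/C(C[Si](C)(C)C)=C(\C)CC/C(C)=C/CO[Si](C)(C)C(C)(C)C | intermediate
20 | methyl (4S,5S,9S,10R)-15-{[tert-butyl(dimethyl)silyl]oxy}-10-hydroxyhalima-8(17),13(E)-dien-19-oate (trans-fused; 10-OH β, 5-H α, 9-CH3 α) | COC(=O)[C@@]1(C)CCC[C@@]2(O)[C@H]1CCC(=C)[C@]2(C)CC/C(C)=C/CO[Si](C)(C)C(C)(C)C | intermediate
21 | methyl (4S,5S,8R,9S,10R)-15-{[tert-butyl(dimethyl)silyl]oxy}-10-hydroxyhalim-13(E)-en-19-oate (8-CH3 α) | COC(=O)[C@@]1(C)CCC[C@@]2(O)[C@H]1CC[C@@H](C)[C@]2(C)CC/C(C)=C/CO[Si](C)(C)C(C)(C)C | intermediate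
22 | methyl (4S,5R,8R,9S)-15-{[tert-butyl(dimethyl)silyl]oxy}halima-1(10),13(E)-dien-19-oate | COC(=O)[C@@]1(C)CCC=C2[C@H]1CC[C@@H](C)[C@]2(C)CC/C(C)=C/CO[Si](C)(C)C(C)(C)C | intermediate
23 | methyl (4S,5R,8R,9S)-15-hydroxyhalima-1(10),13(E)-dien-19-oate | COC(=O)[C@@]1(C)CCC=C2[C@H]1CC[C@@H](C)[C@]2(C)CC/C(C)=C/CO | intermediate
24 | methyl (4S,5R,8R,9S)-15-(formyloxy)halima-1(10),13(E)-dien-19-oate (CNP0188193.1) | COC(=O)[C@@]1(C)CCC=C2[C@H]1CC[C@@H](C)[C@]2(C)CC/C(C)=C/COC=O | target

**Step count and risks**

Total step count: 15. Longest linear sequence: 12 steps (steps 4–10, then 11–15); the ring-A branch (steps 1–3) joins at step 11.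

Steps most likely to fail:

1. Step 11 (Proposed new method). The alkylpalladium stage may lose a β-hydride, or 7 may lose HI, to give the exocyclic enone, which would also erase C5. Coupling may occur at the fully substituted allyl terminus, or the π-allyl complex may be desilylated. At the Lewis-acid stage protodesilylation, lactonisation of the C10 alkoxide onto the C19 ester or a cis-fused closure may compete. Fallback with known chemistry, setting out from 7 and 16 and returning at 20: alcohol 16 is acetylated (Ac2O, pyridine) to (2Z,6E)-8-{[tert-butyl(dimethyl)silyl]oxy}-3,6-dimethyl-2-[(trimethylsilyl)methyl]octa-2,6-dien-1-yl acetate F1. Iodide 7 and F1 are then joined in a nickel-catalysed reductive cross-electrophile allylation (NiCl2(dme), 4,4′-di-tert-butyl-2,2′-bipyridine, Zn, DMA, 25 °C), in which the C6 radical is captured at nickel and bonded to the unsubstituted allyl terminus; this gives ketone 19, which is now isolated. A separate Hosomi–Sakurai cyclisation of 19 (TiCl4, CH2Cl2, −78 °C) then gives 20.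

2. Step 13. The tertiary sulfamate may ionise to the C10 cation, followed by methyl migration from C9, capture by the C19 ester carbonyl (lactone formation) or proton loss toward C5. Fallback, setting out from 21 and returning at 22: the elimination mode is changed from syn to anti by way of the chlorosulfite (SOCl2, pyridine, −30 °C, E2), where pyridine should remove the axial C1 α-hydrogen in preference to the more shielded H5 next to the quaternary C4. This fallback makes no further compound (F0).

3. Step 9. Carbometalation of the internal alkyne may be incomplete or not regioselective, and C-methylation of the hindered alkenylmagnesium may be slow, so that protonation competes. Fallback, setting out from 14 and returning at 16: the alkenylmagnesium alkoxide 15 is quenched with iodine to give (2E,6E)-8-{[tert-butyl(dimethyl)silyl]oxy}-3-iodo-6-methyl-2-[(trimethylsilyl)methyl]octa-2,6-dien-1-ol F2, which is isolated and methylated by a stereoretentive Negishi coupling (Me2Zn, Pd(PPh3)4, THF, 25 °C) to 16.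

Further compounds
F1 | step 11 | (2Z,6E)-8-{[tert-butyl(dimethyl)silyl]oxy}-3,6-dimethyl-2-[(trimethylsilyl)methyl]octa-2,6-dien-1-yl acetate | CC(=O)OC/C(C[Si](C)(C)C)=C(\C)CC/C(C)=C/CO[Si](C)(C)C(C)(C)C
F0 | step 13 | none | none
F2 | step 9 | (2E,6E)-8-{[tert-butyl(dimethyl)silyl]oxy}-3-iodo-6-methyl-2-[(trimethylsilyl)methyl]octa-2,6-dien-1-ol | OC/C(C[Si](C)(C)C)=C(\I)CC/C(C)=C/CO[Si](C)(C)C(C)(C)C
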